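Don't read this row as a yield that climbs with the ligand charge. Complex with two exchanged sits in the middle of a chain, and you read it at a fixed time.

| flask | starting complex | incoming ligand | time |
|---|---|---|---|
| Saturday's | 20 mM | 12.0 mM | 6.0 min |
| Thursday's | 20 mM | 25.0 mM | 6.0 min |
| Tuesday's | 20 mM | 50.0 mM | 6.0 min |
| Monday's | 20 mM | 100 mM | 6.0 min |
| Wednesday's | 20 mM | 200 mM | 6.0 min |

    starting complex + incoming ligand → leaving ligand + complex with one exchanged (k1 = 0.26 M⁻¹ s⁻¹)
    complex with one exchanged + incoming ligand → leaving ligand + complex with two exchanged (k2 = 0.088 M⁻¹ s⁻¹)
    complex with two exchanged + incoming ligand → leaving ligand + complex with three exchanged (k3 = 0.044 M⁻¹ s⁻¹)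
    complex with two exchanged → over-reaction product (k4 = 0.011 s⁻¹)

- "hardly changes" means that all values lie within two and a half points (for a concentration: within two and a half percent of the largest)
- run time (Saturday's): 6.0 min

* amount of complex with two exchanged at the end, in percent of the starting complex charged for Saturday's, Thursday's, Tuesday's, Monday's, Wednesday's, in this order
* the course of these numbers from the first flask to the last (falls, then rises / rises, then falls / hardly changes / falls all the way / rises all the way)

1. Replace the ligand curve by a mean, which makes the exchanges pseudo-first-order. Take the larger of charge minus complex charge and 0.5 of the charge. That gives Tuesday's 30.0 mM and Monday's 80.0 mM, and Wednesday's 180 mM.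

2. Multiply by 0.088 M⁻¹ s⁻¹ and the run time. Tuesday's flask gets 0.950, Monday's 2.53, Wednesday's 5.70. This exposure x is the number of lifetimes of complex with one exchanged that the run lasts.

3. Read the outcome off x. With q = 2.95, the fraction of complex with one exchanged is b = q/(q−1)·(e^−x − e^−qx). So b is 0.493 on Tuesday's, 0.119 on Monday's and 0.00505 on Wednesday's.

4. Test whether x is enough. It isn't. Complex with two exchanged drains by the third exchange and by over-reaction. On Tuesday's that drain constant is 0.739 min⁻¹, so its lifetime of 1.35 min is short against the run. So it follows its feed: c = k·b, where k is feed constant over drain constant. That gives 10.6% for Tuesday's and 5.77% for Monday's. Monday's feed fades at 0.422 min⁻¹ against a drain of 0.871 min⁻¹, and Wednesday's at 0.950 min⁻¹ against 1.14 min⁻¹. While a feed fades, c lags above k·b, so expect Monday's and Wednesday's to stand above their hand values, 5.77% and 0.422%. Saturday's mean of 6.00 mM gives x = 0.190, b = 0.388 and c = 1.82%, below Tuesday's. So the row should rise, then fall.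

The forecast gives 0.9%, 3.6%, 9%, 10%, 2.1%, so rises, then falls, and says “the maximum lies near 100 mM or just below”.

The flask gives 0.960%, 3.65%, 9.12%, 9.66%, 2.25%: rises, then falls. Monday's 9.66% stands above the hand value 5.77%, and that flask still holds 15.9% complex with one exchanged. The row turns at a charge of 74 mM, whose exposure of 1.72 is higher than Tuesday's and lower than Monday's 2.53.

(The rate constants are those of an exercise; what happens was integrated by code.)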